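## Structural features

The target is a fully substituted tetrahydrofuran, labelled here O1, C2 (4-hydroxyphenyl), C3 (2,4-dihydroxybenzoyl, ketone carbon C7), C4 (hydroxy(4-hydroxyphenyl)methyl, carbinol carbon C6) and C5 (2,4-dihydroxyphenyl); the only other rings are the four benzene rings. Five stereocentres stand in a row, C2–C3–C4–C5 in the ring and C6 on the side chain, and all five are R. On the ring the C2 aryl group is trans to the C3 aroyl group, while the substituents on C3, C4 and C5 are all cis, so the C5 aryl group sits on the crowded face. Fragile points are the six free phenols, the three benzylic C–O bonds (C2–O1, C5–O1, C6–OH) that ortho- or para-hydroxyaryl groups can ionise to quinone methides, the epimerisable C3 next to the ketone, the ring oxygen β to that ketone (retro-oxa-Michael opening) and the γ-hydroxy ketone, which can close to a hemiketal. The real difficulty is the all-cis C3/C4/C5 triad with its contra-thermodynamic C5 aryl group. The plan exploits two facts: C5–O1–C2, with one aryl group on each carbon, is the backbone of a carbonyl ylide, and C3–C4 with C7 and C6 cis, tied through the oxygen on C6, is a γ-aryl butenolide. Their union is a cis-fused 3,7-dioxabicyclo[3.3.0]octanone whose convex face allows C5 to be set after the ring is made.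

## Logic of the disconnections

**27 to 26 to 25.** The six phenolic O–H bonds are traced back to four O–benzyl bonds (27 from 26) and two O–silyl bonds (26 from 25). The silyl pair is dictated by the carbene chemistry at the C5 aryl group, the benzyl set by the organometallic step and the radical step. The gain is that every polar group is masked until the end. The demand is that both unmaskings are close to neutral, so that C3, the benzylic C–O bonds and the β-alkoxy ketone survive.

**25 to 19 and 21.** The C7–aryl bond is cut. C7 and the oxygen on C6 are then one lactone, which hides the γ-hydroxy ketone, locks C3 and C4 cis and leaves only one electrophilic carbonyl. The aryl unit comes from 21 through 22 and 23. The forward step must stop after one addition (lactolate 24) and must not enolise at C3.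

**19 to 16 to 15.** The C5–H bond is replaced by a C5–carboxyl bond. The carboxyl group is what makes C5 the nucleophilic end of an ylide, and its removal through a planar radical (17, 18) allows C5 to be set on the convex face whichever epimer the cycloaddition gives. The demand is hydrogen transfer to one face and a radical that does not fragment.

**15 to 13, 2 and 8.** The bonds C5–O1, C4–C5 and C2–C3 are cut. This removes the ring and four stereocentres in one operation and gives three fragments of similar size through ylide 14. The forward step needs chemoselectivity (alkene before a second aldehyde), regioselectivity, facial selectivity and exo selectivity.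

**8 to 7 to 5 and 6, and 5 to 1 and 2.** The ring alkene is cut (ring-closing metathesis), then the ester C–O bond, then the carbinol–alkenyl bond. One simple carbinol centre, the later C6, remains as the only source of absolute configuration. It has to come from an enantioselective alkenyl transfer through 3 and 4.

**13 to 12 to 11 to 9.** The C=N2 bond is cut (diazo transfer), then the ester C–O bond, then the three O–Si bonds (through 10). Silylation must precede esterification, because the free ortho-phenol would otherwise lactonise.

**21 to 20.** The two O–benzyl bonds are cut, which leads back to a commercial bromoresorcinol.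

## Other disconnections considered

**Alternative 1:** The cut is at C2–C3 and C4–C6. The chain C7–C3–C4–C5 becomes the succinyl bis-imide A1 and both carbinols come from two molecules of 2. Forward, the twofold (Z)-boron enolate of A1 (Bu2BOTf, iPr2NEt) adds to 2 through chair transition states to give the twofold-symmetric syn,syn bis-aldol A2.

- In its favour: the hidden twofold axis is used. C2/C6 are both R carbinols and C3/C4 are both R, so one aldehyde and one auxiliary should set four of the five stereocentres by a well-understood aldol.
- Against it: the second enolisation of a 1,4-dicarbonyl compound next to a boron enolate is not routine. An aldolate can lactonise onto the distal imide between the two aldol events. Aldolates of electron-rich aldehydes revert easily. A2 has two identical ends that must become different carbons: C5 (aryl and H on an ether carbon) and C7 (aryl ketone).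
- The sensible continuation is lactonisation of A2 to A8, so this plan shares its end-game with alternative 3. C5 would be set by hydride addition to an oxocarbenium ion on the convex face.
- Comparison, structure: it is the better plan in using the symmetry that the chosen plan ignores, and it is the equal of the chosen plan in how C5 is set.
- Comparison, mechanism: auxiliary control is more predictable than the facial and exo selectivity of a new cycloaddition, so it is better there. It is worse in needing two equivalents of auxiliary and of boron triflate, against a catalytic amount of Rh2(OAc)4.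
- Comparison, step economy: probably about equal, estimated at nine to ten operations, provided the twofold enolisation works.

**Alternative 2:** The cut is the C7–aryl bond, with the ortho oxygen of the new ring coming from the carboxyl group. Forward, the caesium salt of acid A3 adds through oxygen to aryne A5 (from silyl triflate A4 and CsF), and the aryl anion then takes the acyl group through a four-membered transition state to give the 2-hydroxyaryl ketone A6.

- In its favour: the ortho-hydroxy ketone appears directly, without an organolithium reagent and with no risk of double addition. On that chemoselectivity point it is the better method compared with step 11.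
- Against it: it is only a late tactic. It builds neither the ring nor a stereocentre, so A3 would still have to come from a route like the chosen one, with hydrolysis of the lactone and silylation of C6–OH added.
- Further against it: A4 needs several steps of its own. The chlorine that steers the aryne must be removed in a later reduction. The acyl shift on an α-branched acid competes with simple protonation to the aryl ester. Caesium phenoxide in warm acetonitrile is a threat to C3.
- Comparison: structurally it is neutral, mechanistically it trades one known risk for several, and in step economy it is clearly worse.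

**Alternative 3:** The cuts are the C2–H and C6–H bonds and the two lactone C–O bonds. Forward, the diaroylsuccinate A7 is reduced twice by RuCl(p-cymene)[(R,R)-TsDPEN] with HCO2H/Et3N while its α-centres equilibrate, and each new R carbinol lactonises on the distal ester to give the exo,exo dilactone A8.

- In its favour: it is catalytic, uses the twofold symmetry, forms four stereocentres and two rings in one step, and relies on a known reaction type.
- Also in its favour: because the two resorcinol units could then both come from 22 with benzyl protection throughout, a single final hydrogenolysis would suffice.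
- Against it: A7 is a 1,4-diketone that can cyclodehydrate to a furan in the acidic medium. The syn relation between each carbinol and its α-centre, and the correct C3/C4 relation, must all come from the dynamic resolution, and this is substrate-dependent for α-alkyl β-keto esters.
- Further against it: A8 must then take two different, sequential aryl additions, with an ionic lactol reduction in between.
- Comparison, structure: it is better in using the symmetry.
- Comparison, mechanism: it is better in resting on precedented steps, but weaker in that one catalyst has to control four centres at once, whereas the chosen plan derives everything from one simple carbinol.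
- Comparison, step economy: it is better, estimated at about eight operations against thirteen.

Key step: step 7

Remark on the chemistry: the target is taken as the open γ-hydroxy ketone; hemiketal tautomers of 25–27 are treated as equivalent. In 15 the centres C2, C3, C4 and C6 already have the configuration of 27; only C5 is opposite (aryl exo) and is corrected in step 9. Compound 8 is R, which is what C6 of 27 requires.

## Route

**Step 1**
Reactants: 1 hex-1-yne; 2 4-(benzyloxy)benzaldehyde
Product: 5 (R,E)-1-[4-(benzyloxy)phenyl]hept-2-en-1-ol, via hexenylborane 3 (not isolated), via hexenylzinc 4 (not isolated)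
Conditions: Cy2BH (from BH3·SMe2, cyclohexene), toluene, 0 °C to rt; Et2Zn, −78 °C; (+)-3-exo-morpholinoisoborneol (5 mol %), 2, −10 °C; aq NH4Cl
Reagents that add atoms: none
Why: Syn hydroboration of the alkyne and boron-to-zinc exchange give the (E)-alkenylzinc, and the zinc amino-alkoxide catalyst should deliver it to the Re face of the aldehyde (catalytic asymmetric alkenylzinc addition), setting the later C6 as R; the (+)-ligand is chosen by analogy with its antipode, which directs Si-face transfer. The butyl end is lost in step 3, so the hexenyl group serves as a vinyl equivalent.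

**Step 2**
Reactants: 5 (R,E)-1-[4-(benzyloxy)phenyl]hept-2-en-1-ol; 6 acryloyl chloride
Product: 7 (R,E)-1-[4-(benzyloxy)phenyl]hept-2-en-1-yl acrylate
Conditions: iPr2NEt, DMAP (cat.), CH2Cl2, −20 to 0 °C
Reagents that add atoms: none
Why: O-Acylation of a secondary alcohol by an acid chloride; the stereocentre is not touched, and excess base at low temperature should suppress ionisation of the electron-rich allylic, benzylic ester to its transposed isomer.

**Step 3**
Reactants: 7 (R,E)-1-[4-(benzyloxy)phenyl]hept-2-en-1-yl acrylate
Product: 8 (R)-5-[4-(benzyloxy)phenyl]furan-2(5H)-one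
Conditions: second-generation Grubbs catalyst RuCl2(=CHPh)(H2IMes)(PCy3) (5 mol %), CH2Cl2 (0.01 M), 40 °C
Reagents that add atoms: none
Why: Ring-closing metathesis of an allylic acrylate to a butenolide; the ruthenium alkylidene should load at the electron-richer disubstituted alkene, close onto the acrylate and release hex-1-ene, with the stereocentre as a spectator.

**Step 4**
Reactants: 9 2,4-dihydroxyphenylacetic acid
Product: 11 2-[2,4-bis(tert-butyldimethylsilyloxy)phenyl]acetic acid, via silyl ester 10 (not isolated)
Conditions: TBSCl (3.5 equiv), imidazole, DMF, rt; then AcOH, MeOH/H2O, rt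
Reagents that add atoms: tert-butyldimethylsilyl chloride, CC(C)(C)[Si](C)(C)Cl
Why: Exhaustive silylation, then selective hydrolysis of the labile silyl ester under mild acid that aryl silyl ethers tolerate; silylating before esterification keeps the ortho-phenol from lactonising to a benzofuranone.

**Step 5**
Reactants: 11 2-[2,4-bis(tert-butyldimethylsilyloxy)phenyl]acetic acid
Product: 12 2,2,2-trichloroethyl 2-[2,4-bis(tert-butyldimethylsilyloxy)phenyl]acetate
Conditions: Cl3CCH2OH, DCC, DMAP (cat.), CH2Cl2, 0 °C to rt
Reagents that add atoms: 2,2,2-trichloroethanol, OCC(Cl)(Cl)Cl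
Why: Steglich esterification of an arylacetic acid with a weakly nucleophilic alcohol; the trichloroethyl ester is chosen because zinc removes it later without base or fluoride.

**Step 6**
Reactants: 12 2,2,2-trichloroethyl 2-[2,4-bis(tert-butyldimethylsilyloxy)phenyl]acetate
Product: 13 2,2,2-trichloroethyl 2-[2,4-bis(tert-butyldimethylsilyloxy)phenyl]-2-diazoacetate
Conditions: p-ABSA, DBU, MeCN, 0 °C
Reagents that add atoms: 4-acetamidobenzenesulfonyl azide, CC(=O)Nc1ccc(cc1)S(=O)(=O)N=[N+]=[N-]
Why: Regitz diazo transfer to the arylacetate enolate, the standard entry to aryldiazoacetates; anhydrous conditions and short reaction time should keep the aryl silyl ethers intact.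

**Step 7**
Reactants: 13 2,2,2-trichloroethyl 2-[2,4-bis(tert-butyldimethylsilyloxy)phenyl]-2-diazoacetate; 2 4-(benzyloxy)benzaldehyde; 8 (R)-5-[4-(benzyloxy)phenyl]furan-2(5H)-one
Product: 15 cis-fused tetrahydrofuran lactone with quaternary C5 carrying the trichloroethyl ester endo, via carbonyl ylide 14 (not isolated)
Conditions: Rh2(OAc)4 (2 mol %), 4 Å MS, CH2Cl2, 40 °C; 8 (1.0 equiv), 2 (1.5 equiv), 13 (1.5 equiv) added over 4 h
Reagents that add atoms: none
Why: Proposed new method: Rh2(OAc)4 (divalent rhodium) should expel N2 from 13, the electrophilic rhodium-bound carbene should be captured by the carbonyl oxygen of 2 (C5–O1), and the released ylide 14, nucleophilic at the ester-bearing C5 and electrophilic at the aryl-stabilised C2, should add to 8 with C5 on the β-carbon C4 and C2 on the α-carbon C3; the closest known reaction type is the Rh2(OAc)4-catalysed three-component union of aryldiazoacetates, aryl aldehydes and electron-poor alkenes, extended here to a γ-substituted butenolide. The tetrahydrofuran ring closes in a thermally allowed six-electron suprafacial (3+2) cycloaddition, concerted but asynchronous with C4–C5 ahead of C2–C3, so no separate endo-trig closure is needed. C3 and C4 are cis because the addition is suprafacial across the ring alkene, and their absolute sense follows from approach of 14 to the face of 8 anti to the C6 aryl group. C2 is controlled by the aryl group of the C2=O1 terminus lying outside the ylide and exo to the lactone. C5 depends on whether ester or aryl sits inside the ylide; it is drawn ester endo, and both epimers converge in step 9. The step needs chemoselectivity for the alkene over a second aldehyde (dioxolane) and over closure to an oxirane, which slow addition of 13, a small excess of 2 and the strained conjugated alkene of 8 should provide; regioselectivity, from the match of ylide polarity with the Michael polarity of 8; facial selectivity, from the C6 aryl group; and exo selectivity, from the bulk of the C2 aryl group. Silyl and not benzyl ethers on 13 avoid carbene insertion into an ortho O–CH2 bond.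

**Step 8**
Reactants: 15 cis-fused tetrahydrofuran lactone trichloroethyl ester
Product: 16 the corresponding C5 carboxylic acid
Conditions: Zn dust, AcOH, THF, rt
Reagents that add atoms: none
Why: Reductive β-elimination of the 2,2,2-trichloroethyl ester by zinc (two-electron transfer, loss of chloride and 1,1-dichloroethene) under weakly acidic conditions that leave the lactone, the benzyl and silyl ethers and all stereocentres untouched.

**Step 9**
Reactants: 16 C5 carboxylic acid
Product: 19 cis-fused lactone with C5–H and the C5 aryl group endo, via Barton ester 17 (not isolated), via C5 radical 18 (not isolated)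
Conditions: N-hydroxypyridine-2-thione, DCC, CH2Cl2, dark, 0 °C to rt; then t-BuSH (10 equiv), hν (white LED), 0 °C
Reagents that add atoms: none
Why: Barton reductive decarboxylation: the thiohydroxamate ester should fragment to the planar, aryl- and oxygen-stabilised radical 18, which takes hydrogen from the bulky thiol on the convex face, anti to the lactone ring on C4, so that hydrogen ends exo and the aryl group endo as in the target; the precedent type is reductive decarboxylation of cyclic α-alkoxy acids with stereoselective thiol quench. β-Scission of O1–C2 is disfavoured because that bond lies near the nodal plane of the radical orbital.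

**Step 10**
Reactants: 20 4-bromobenzene-1,3-diol
Product: 21 2,4-bis(benzyloxy)-1-bromobenzene
Conditions: BnBr, K2CO3, DMF, 60 °C
Reagents that add atoms: benzyl bromide, BrCc1ccccc1
Why: Williamson ether synthesis on both phenols; benzyl ethers tolerate the aryllithium reagent, whereas an ortho-silyl ether would migrate to carbon.

**Step 11**
Reactants: 21 2,4-bis(benzyloxy)-1-bromobenzene; 19 cis-fused lactone with C5–H
Product: 25 γ-hydroxy ketone carrying the 2,4-bis(benzyloxy)benzoyl group on C3, via aryllithium 22 (not isolated), via arylcerium 23 (not isolated), via cerium lactolate 24 (not isolated)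
Conditions: 21 (1.5 equiv), n-BuLi, THF, −78 °C; CeCl3 (anhydrous), −78 °C; then 19, −78 °C; aq NH4Cl
Reagents that add atoms: none
Why: Bromine–lithium exchange, transmetallation to the less basic and more oxophilic organocerium reagent and addition to the exo face of the lactone carbonyl should give the tetrahedral lactolate 24, which persists at −78 °C and so prevents a second addition; work-up opens it to the hydroxy ketone. C3 is safe because the reagent does not enolise and a trans-fused alternative is not accessible; no new stereocentre remains.

**Step 12**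
Reactants: 25 γ-hydroxy ketone with silyl ethers on the C5 aryl group
Product: 26 the corresponding C5-aryl diphenol
Conditions: TBAF, AcOH (1:1), THF, 0 °C
Reagents that add atoms: none
Why: Fluoride cleavage of the two aryl silyl ethers; the acetic acid buffer keeps phenoxide and enolate concentrations low, so that quinone-methide opening at C5, epimerisation at C3 and retro-oxa-Michael opening should not be triggered.

**Step 13**
Reactants: 26 tetra-O-benzyl diphenol
Product: 27 CNP0244141.1
Conditions: H2 (1 atm), Pd/C (10 %), EtOAc/EtOH, rt
Reagents that add atoms: none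
Why: Hydrogenolysis of four aryl benzyl ethers under neutral conditions; aryl O–benzyl bonds cleave much faster than the secondary benzylic C–O bonds of the ring and of C6, and the reaction is stopped once four equivalents of H2 are taken up.

## Compound list

1 | hex-1-yne | C#CCCCC | starting material
2 | 4-(benzyloxy)benzaldehyde | O=Cc1ccc(OCc2ccccc2)cc1 | starting material
3 | (E)-dicyclohexyl(hex-1-en-1-yl)borane | CCCC/C=C/B(C1CCCCC1)C1CCCCC1 | intermediate
4 | (E)-ethyl(hex-1-en-1-yl)zinc | CCCC/C=C/[Zn]CC | intermediate
5 | (R,E)-1-[4-(benzyloxy)phenyl]hept-2-en-1-ol | CCCC/C=C/[C@@H](O)c1ccc(OCc2ccccc2)cc1 | intermediate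
6 | acryloyl chloride | C=CC(=O)Cl | starting material
7 | (R,E)-1-[4-(benzyloxy)phenyl]hept-2-en-1-yl acrylate | CCCC/C=C/[C@@H](OC(=O)C=C)c1ccc(OCc2ccccc2)cc1 | intermediate
8 | (R)-5-[4-(benzyloxy)phenyl]furan-2(5H)-one | O=C1C=C[C@@H](O1)c1ccc(OCc2ccccc2)cc1 | intermediate
9 | 2,4-dihydroxyphenylacetic acid | OC(=O)Cc1ccc(O)cc1O | starting material
10 | tert-butyldimethylsilyl 2-[2,4-bis(tert-butyldimethylsilyloxy)phenyl]acetate | CC(C)(C)[Si](C)(C)OC(=O)Cc1ccc(O[Si](C)(C)C(C)(C)C)cc1O[Si](C)(C)C(C)(C)C | intermediate
11 | 2-[2,4-bis(tert-butyldimethylsilyloxy)phenyl]acetic acid | OC(=O)Cc1ccc(O[Si](C)(C)C(C)(C)C)cc1O[Si](C)(C)C(C)(C)C | intermediate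
12 | 2,2,2-trichloroethyl 2-[2,4-bis(tert-butyldimethylsilyloxy)phenyl]acetate | ClC(Cl)(Cl)COC(=O)Cc1ccc(O[Si](C)(C)C(C)(C)C)cc1O[Si](C)(C)C(C)(C)C | intermediate
13 | 2,2,2-trichloroethyl 2-[2,4-bis(tert-butyldimethylsilyloxy)phenyl]-2-diazoacetate | ClC(Cl)(Cl)COC(=O)C(=[N+]=[N-])c1ccc(O[Si](C)(C)C(C)(C)C)cc1O[Si](C)(C)C(C)(C)C | intermediate
14 | carbonyl ylide: C5 carries the trichloroethyl ester and the 2,4-bis(silyloxy)phenyl group, C2 carries H and 4-(benzyloxy)phenyl (aryl groups outside, ester inside in the reacting geometry) | ClC(Cl)(Cl)COC(=O)[C-](c1ccc(O[Si](C)(C)C(C)(C)C)cc1O[Si](C)(C)C(C)(C)C)[O+]=Cc1ccc(OCc2ccccc2)cc1 | intermediate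
15 | 2,2,2-trichloroethyl ester of the cis-fused tetrahydrofuran γ-lactone acid (3,7-dioxabicyclo[3.3.0]octan-8-one core; labels of the target): lactone C7(=O)–O–C6; C2 4-(benzyloxy)phenyl exo; C5 quaternary with 2,4-bis(tert-butyldimethylsilyloxy)phenyl exo and ester endo; C6 R with 4-(benzyloxy)phenyl exo | O=C2[C@@H]1[C@H]([C@@H](O2)c3ccc(OCc4ccccc4)cc3)[C@@](C(=O)OCC(Cl)(Cl)Cl)(c3ccc(O[Si](C)(C)C(C)(C)C)cc3O[Si](C)(C)C(C)(C)C)O[C@H]1c1ccc(OCc2ccccc2)cc1 | intermediate
16 | C5 carboxylic acid of 15 (same configuration) | O=C2[C@@H]1[C@H]([C@@H](O2)c3ccc(OCc4ccccc4)cc3)[C@@](C(=O)O)(c3ccc(O[Si](C)(C)C(C)(C)C)cc3O[Si](C)(C)C(C)(C)C)O[C@H]1c1ccc(OCc2ccccc2)cc1 | intermediate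
17 | Barton ester of 16: 2-thioxopyridin-1(2H)-yl ester of the C5 acid | O=C2[C@@H]1[C@H]([C@@H](O2)c3ccc(OCc4ccccc4)cc3)[C@@](C(=O)On3ccccc3=S)(c3ccc(O[Si](C)(C)C(C)(C)C)cc3O[Si](C)(C)C(C)(C)C)O[C@H]1c1ccc(OCc2ccccc2)cc1 | intermediate
18 | planar C5 radical of the cis-fused lactone | O=C2[C@@H]1[C@H]([C@@H](O2)c3ccc(OCc4ccccc4)cc3)[C](c3ccc(O[Si](C)(C)C(C)(C)C)cc3O[Si](C)(C)C(C)(C)C)O[C@H]1c1ccc(OCc2ccccc2)cc1 | intermediate
19 | cis-fused tetrahydrofuran γ-lactone with C5–H: C2 4-(benzyloxy)phenyl exo; C5 2,4-bis(tert-butyldimethylsilyloxy)phenyl endo (cis to the C4–C6 bond); C6 R with 4-(benzyloxy)phenyl exo | O=C2[C@@H]1[C@H]([C@@H](O2)c3ccc(OCc4ccccc4)cc3)[C@H](c3ccc(O[Si](C)(C)C(C)(C)C)cc3O[Si](C)(C)C(C)(C)C)O[C@H]1c1ccc(OCc2ccccc2)cc1 | intermediate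
20 | 4-bromobenzene-1,3-diol | Oc1ccc(Br)c(O)c1 | starting material
21 | 2,4-bis(benzyloxy)-1-bromobenzene | Brc1ccc(OCc2ccccc2)cc1OCc1ccccc1 | intermediate
22 | [2,4-bis(benzyloxy)phenyl]lithium | [Li]c1ccc(OCc2ccccc2)cc1OCc1ccccc1 | intermediate
23 | [2,4-bis(benzyloxy)phenyl]cerium dichloride | Cl[Ce](Cl)c1ccc(OCc2ccccc2)cc1OCc1ccccc1 | intermediate
24 | cerium lactolate: tetrahedral adduct of 23 at C7 of 19 (configuration at C7 not defined) | Cl[Ce](Cl)OC2(c3ccc(OCc4ccccc4)cc3OCc3ccccc3)[C@@H]1[C@H]([C@@H](O2)c3ccc(OCc4ccccc4)cc3)[C@H](c3ccc(O[Si](C)(C)C(C)(C)C)cc3O[Si](C)(C)C(C)(C)C)O[C@H]1c1ccc(OCc2ccccc2)cc1 | intermediate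
25 | [2,4-bis(benzyloxy)phenyl]{(2R,3R,4R,5R)-2-[4-(benzyloxy)phenyl]-4-[(R)-[4-(benzyloxy)phenyl](hydroxy)methyl]-5-[2,4-bis(tert-butyldimethylsilyloxy)phenyl]oxolan-3-yl}methanone | O=C(c1ccc(OCc2ccccc2)cc1OCc1ccccc1)[C@@H]1[C@H]([C@@H](O)c2ccc(OCc3ccccc3)cc2)[C@H](c2ccc(O[Si](C)(C)C(C)(C)C)cc2O[Si](C)(C)C(C)(C)C)O[C@H]1c1ccc(OCc2ccccc2)cc1 | intermediate
26 | [2,4-bis(benzyloxy)phenyl]{(2R,3R,4R,5R)-2-[4-(benzyloxy)phenyl]-4-[(R)-[4-(benzyloxy)phenyl](hydroxy)methyl]-5-(2,4-dihydroxyphenyl)oxolan-3-yl}methanone | O=C(c1ccc(OCc2ccccc2)cc1OCc1ccccc1)[C@@H]1[C@H]([C@@H](O)c2ccc(OCc3ccccc3)cc2)[C@H](c2ccc(O)cc2O)O[C@H]1c1ccc(OCc2ccccc2)cc1 | intermediate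
27 | CNP0244141.1, (2,4-dihydroxyphenyl){(2R,3R,4R,5R)-5-(2,4-dihydroxyphenyl)-4-[(R)-hydroxy(4-hydroxyphenyl)methyl]-2-(4-hydroxyphenyl)oxolan-3-yl}methanone | O=C(c1ccc(O)cc1O)[C@@H]1[C@H]([C@@H](O)c2ccc(O)cc2)[C@H](c2ccc(O)cc2O)O[C@H]1c1ccc(O)cc1 | target

## Step count and risks

Total: 13 steps. Longest linear sequence: 9 steps (steps 1–3 or 4–6, then 7, 8, 9, 11, 12, 13).

**Step 7 (key step, Proposed new method).** The most likely failure is diversion of the ylide before it meets the alkene: closure to the oxirane or capture by a second aldehyde to a dioxolane. The ylide of an electron-rich aldehyde is short-lived and a β-substituted butenolide is only a moderate dipolarophile. Erosion of exo selectivity at C2 is the second concern.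

Fallback, from 13 (with 2 and 8), back at 15: the ylide is made in two known stages. Rh2(OAc)4 with 13 and 2 alone should give the oxirane 2,2,2-trichloroethyl 3-[4-(benzyloxy)phenyl]-2-[2,4-bis(tert-butyldimethylsilyloxy)phenyl]oxirane-2-carboxylate F1 (carbene epoxidation of an aldehyde). Heating F1 with 8 in toluene at 110–130 °C in a sealed vessel should open the C–C bond of the oxirane in a conrotatory sense to the same ylide, which the alkene traps in the absence of any competing aldehyde (thermal oxirane-to-carbonyl-ylide cycloaddition with electron-poor alkenes). This returns to the route at 15.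

**Step 9.** Hydrogen transfer to the stabilised, hindered radical may be slow, so that recombination to a C5 pyridyl sulfide, poor facial selectivity (the C2 aryl group also lies on the convex face) or thiyl-mediated reversible hydrogen abstraction at C5 and C2 compete.

Fallback, from 16, back at 19: an ionic sequence. Oxidative decarboxylation with Pb(OAc)4 (tetravalent lead) in benzene/pyridine should give the C5 acetoxy ketal, 5-acetoxy derivative of lactone 19 F2. Et3SiH with BF3·OEt2 in CH2Cl2 at −78 °C should then reduce the aryl-stabilised oxocarbenium ion by hydride delivery on the convex face, giving 19.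

**Step 11.** The lactolate may collapse early, which would lead to a second aryl addition, or the reagent may act as a base.

Fallback, from 19, back at 26: the lactone is opened with MeNH(OMe)·HCl/AlMe3 to the Weinreb amide, N-methoxy-N-methyl amide of the C6-hydroxy acid F3. The C6 hydroxyl is silylated (TESCl, imidazole) to the triethylsilyl ether of the Weinreb amide F4. Reagent 22, made again from 21, adds once to give the C6-O-triethylsilyl ether of ketone 25 F5. The fluoride conditions of step 12 then remove all three silyl groups and give 26.

**Step 13.** Over-reduction is the concern: hydrogenolysis of the para-hydroxybenzylic C6–OH bond, and more slowly of the ring C–O bonds, because free phenols make these bonds more labile.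

Fallback, from 25, back at 27: the order of unmasking is changed and the carbinol is protected. TBSCl/imidazole should give the C6-O-tert-butyldimethylsilyl ether of 25 F6. Hydrogenolysis (H2, Pd/C, EtOAc) should then give the tetraphenol tris(silyl ether) F7. Buffered fluoride (TBAF/AcOH) should remove the three silyl groups and give 27.

**Step 1.** The alkenyl transfer may give insufficient enantiomeric purity, or the assumed facial sense of the ligand may not hold for this aldehyde.

Fallback, from 2, back at 8: vinylmagnesium bromide should give racemic 1-[4-(benzyloxy)phenyl]prop-2-en-1-ol F8. Lipase-catalysed acyl transfer (Candida antarctica lipase B, vinyl acrylate) should acylate the R enantiomer selectively, with aryl as the large and vinyl as the medium group, to give (R)-1-[4-(benzyloxy)phenyl]allyl acrylate F9. Ring-closing metathesis with the second-generation Grubbs catalyst then gives 8.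

## Further compounds

F1 | step 7 | 2,2,2-trichloroethyl 3-[4-(benzyloxy)phenyl]-2-[2,4-bis(tert-butyldimethylsilyloxy)phenyl]oxirane-2-carboxylate (racemic, either diastereomer serves) | ClC(Cl)(Cl)COC(=O)C1(c2ccc(O[Si](C)(C)C(C)(C)C)cc2O[Si](C)(C)C(C)(C)C)OC1c1ccc(OCc2ccccc2)cc1
F2 | step 9 | 5-acetoxy derivative of lactone 19 (C5 acetoxy ketal, both C5 epimers) | O=C2[C@@H]1[C@H]([C@@H](O2)c3ccc(OCc4ccccc4)cc3)C(OC(C)=O)(c3ccc(O[Si](C)(C)C(C)(C)C)cc3O[Si](C)(C)C(C)(C)C)O[C@H]1c1ccc(OCc2ccccc2)cc1
F3 | step 11 | (2R,3R,4R,5R)-2-[4-(benzyloxy)phenyl]-4-[(R)-[4-(benzyloxy)phenyl](hydroxy)methyl]-5-[2,4-bis(tert-butyldimethylsilyloxy)phenyl]-N-methoxy-N-methyloxolane-3-carboxamide | CON(C)C(=O)[C@@H]1[C@H]([C@@H](O)c2ccc(OCc3ccccc3)cc2)[C@H](c2ccc(O[Si](C)(C)C(C)(C)C)cc2O[Si](C)(C)C(C)(C)C)O[C@H]1c1ccc(OCc2ccccc2)cc1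
F4 | step 11 | C6-O-triethylsilyl ether of F3 | CON(C)C(=O)[C@@H]1[C@H]([C@@H](O[Si](CC)(CC)CC)c2ccc(OCc3ccccc3)cc2)[C@H](c2ccc(O[Si](C)(C)C(C)(C)C)cc2O[Si](C)(C)C(C)(C)C)O[C@H]1c1ccc(OCc2ccccc2)cc1
F5 | step 11 | C6-O-triethylsilyl ether of ketone 25 | O=C(c1ccc(OCc2ccccc2)cc1OCc1ccccc1)[C@@H]1[C@H]([C@@H](O[Si](CC)(CC)CC)c2ccc(OCc3ccccc3)cc2)[C@H](c2ccc(O[Si](C)(C)C(C)(C)C)cc2O[Si](C)(C)C(C)(C)C)O[C@H]1c1ccc(OCc2ccccc2)cc1
F6 | step 13 | C6-O-tert-butyldimethylsilyl ether of ketone 25 | O=C(c1ccc(OCc2ccccc2)cc1OCc1ccccc1)[C@@H]1[C@H]([C@@H](O[Si](C)(C)C(C)(C)C)c2ccc(OCc3ccccc3)cc2)[C@H](c2ccc(O[Si](C)(C)C(C)(C)C)cc2O[Si](C)(C)C(C)(C)C)O[C@H]1c1ccc(OCc2ccccc2)cc1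
F7 | step 13 | tetraphenol tris(tert-butyldimethylsilyl ether): F6 without its four benzyl groups | O=C(c1ccc(O)cc1O)[C@@H]1[C@H]([C@@H](O[Si](C)(C)C(C)(C)C)c2ccc(O)cc2)[C@H](c2ccc(O[Si](C)(C)C(C)(C)C)cc2O[Si](C)(C)C(C)(C)C)O[C@H]1c1ccc(O)cc1
F8 | step 1 | racemic 1-[4-(benzyloxy)phenyl]prop-2-en-1-ol | C=CC(O)c1ccc(OCc2ccccc2)cc1
F9 | step 1 | (R)-1-[4-(benzyloxy)phenyl]allyl acrylate | C=C[C@@H](OC(=O)C=C)c1ccc(OCc2ccccc2)cc1
A1 | alternative 1 | 1,4-bis[(R)-4-benzyl-2-oxo-1,3-oxazolidin-3-yl]butane-1,4-dione | O=C(CCC(=O)N1[C@H](Cc2ccccc2)COC1=O)N1[C@H](Cc2ccccc2)COC1=O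
A2 | alternative 1 | twofold-symmetric syn,syn bis-aldol bis-imide | O=C(N1[C@H](Cc2ccccc2)COC1=O)[C@@H]([C@@H](O)c1ccc(OCc2ccccc2)cc1)[C@H]([C@@H](O)c1ccc(OCc2ccccc2)cc1)C(=O)N1[C@H](Cc2ccccc2)COC1=O
A3 | alternative 2 | (2R,3R,4S,5R)-2-[4-(benzyloxy)phenyl]-4-[(R)-[4-(benzyloxy)phenyl](triisopropylsilyloxy)methyl]-5-[2,4-bis(benzyloxy)phenyl]oxolane-3-carboxylic acid | OC(=O)[C@@H]1[C@H]([C@@H](O[Si](C(C)C)(C(C)C)C(C)C)c2ccc(OCc3ccccc3)cc2)[C@H](c2ccc(OCc3ccccc3)cc2OCc2ccccc2)O[C@H]1c1ccc(OCc2ccccc2)cc1
A4 | alternative 2 | 4-(benzyloxy)-2-chloro-6-(trimethylsilyl)phenyl trifluoromethanesulfonate | C[Si](C)(C)c1cc(OCc2ccccc2)cc(Cl)c1OS(=O)(=O)C(F)(F)F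
A5 | alternative 2 | 5-benzyloxy-3-chlorobenzyne | ClC1=CC(OCc2ccccc2)=CC#C1
A6 | alternative 2 | 4-benzyloxy-6-chloro-2-hydroxyphenyl ketone at C7 | O=C(c1c(Cl)cc(OCc2ccccc2)cc1O)[C@@H]1[C@H]([C@@H](O[Si](C(C)C)(C(C)C)C(C)C)c2ccc(OCc3ccccc3)cc2)[C@H](c2ccc(OCc3ccccc3)cc2OCc2ccccc2)O[C@H]1c1ccc(OCc2ccccc2)cc1
A7 | alternative 3 | dimethyl 2,3-bis[4-(benzyloxy)benzoyl]succinate (α-centres labile) | COC(=O)C(C(=O)c1ccc(OCc2ccccc2)cc1)C(C(=O)OC)C(=O)c1ccc(OCc2ccccc2)cc1
A8 | alternative 3 | exo,exo-2,6-bis[4-(benzyloxy)phenyl]-3,7-dioxabicyclo[3.3.0]octane-4,8-dione | O=C2[C@@H]1[C@H]([C@@H](O2)c3ccc(OCc4ccccc4)cc3)C(=O)O[C@H]1c1ccc(OCc2ccccc2)cc1
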